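Ring B is bought as (R)-carvone: its enone is C9(=O)–C8(CH3)=C7, its α′-carbon is C10 and its isopropenyl carbon is C4 (labdane numbering). Two enolate alkylations give a monocyclic triene carrying methyl and allyl on C10. The key step closes ring A (C1–C5, C10) last: formic acid protonates the isopropenyl group, the tertiary C4 cation is trapped by the allyl terminus (new C3–C4 bond) and formate caps C2. One operation thus builds ring A, the quaternary gem-dimethyl C4 and the equatorial C2–O bond, exploiting the 1,3,5-array C4/C2/C10 of ring A. Methylenation of C9, hydroboration/alkyl–alkyl coupling and a Mitsunobu esterification complete the route.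

Key step: step 3

Remark: bicyclic compounds are named with labdane locants (α = face of H-5, β = face of the C10 methyl). (R)-2-methylbutane-1,4-diol is taken as purchasable; it is otherwise one LiAlH4 reduction away from commercial (R)-methylsuccinic acid.

Step 1
Reactants: 1 (R)-(−)-carvone
Product: 3 (5R,6S)-2,6-dimethyl-5-(prop-1-en-2-yl)cyclohex-2-en-1-one (trans-6-methylcarvone), via lithium dienolate 2 (not isolated)
Conditions: LiN(iPr)2, THF, −78 °C; MeI, −78 → 0 °C
Reagents that add atoms: iodomethane, CI
Why: Kinetic α′-deprotonation of the enone and SN2 methylation of the cross-conjugated dienolate (enolate alkylation); the methyl should enter mainly anti to the isopropenyl group, but this centre is planarised again in step 2, so its configuration is immaterial.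

Step 2
Reactants: 3 trans-6-methylcarvone
Product: 5 (5S,6S)-6-allyl-2,6-dimethyl-5-(prop-1-en-2-yl)cyclohex-2-en-1-one, via lithium enolate 4 (not isolated)
Conditions: LiN(iPr)2, THF, −78 → −20 °C; allyl bromide, DMPU, −78 → 0 °C
Reagents that add atoms: allyl bromide, C=CCBr
Why: Second enolate alkylation: the tetrasubstituted enolate should be attacked on the face anti to the neighbouring isopropenyl group, which sets the quaternary C10 with allyl trans and methyl cis to the isopropenyl group, the relationship needed for a trans ring fusion.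

Step 3
Reactants: 5 (5S,6S)-6-allyl-6-methylcarvone
Product: 7 (2S,5S,10S)-2α-hydroxy-4,4,8,10-tetramethyl-trans-decal-7-en-9-one, via formate ester 6 (not isolated)
Conditions: HCO2H (98%), 25 → 40 °C; evaporate; K2CO3 (cat.), MeOH, 0 °C
Reagents that add atoms: formic acid, O=CO
Why: Formic acid protonates the isopropenyl CH2 (Markovnikov), the tertiary C4 cation is attacked by the terminal vinyl carbon C3 of the allyl group on the adjacent quaternary C10, and formic acid captures the developing secondary cation at C2; methanolysis of the formate then frees the alcohol. The closest known reaction type is the proton-initiated cation–olefin cyclization of 1,6-dienes with a vinyl terminator in formic acid, which gives cyclohexyl formates. Ring A closes in the 6-endo mode with respect to the vinyl group through a chair transition state in which the isopropenyl-derived and allyl-derived arms are trans-diequatorial on ring B, so the trans ring fusion fixed in step 2 is simply carried over. C2 is the only new stereocentre and is controlled by antiperiplanar addition of C4 and formate across the C2=C3 bond in that chair, which places the oxygen equatorial (2α), away from the syn-axial methyls on C4 and C10. The step needs chemoselective protonation of the isopropenyl group and Markovnikov regiochemistry at both alkenes: the ring C7=C8 bond is a deactivated enone that cannot aromatise because C10 is quaternary, the monosubstituted vinyl group is much less basic than the 1,1-disubstituted alkene, and attack through C3 gives the secondary instead of a primary cation. The competing processes are proton loss or hydride shift at C5 and elimination at C2, the latter being corrected by Markovnikov re-addition of formic acid at C2.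

Step 4
Reactants: 7 2α-hydroxy enone
Product: 8 (2S,5S,10S)-4,4,8,10-tetramethyl-9-methylidene-trans-decal-7-en-2α-ol
Conditions: Ph3PCH3Br, KOtBu (3 equiv each), toluene, 90 °C
Reagents that add atoms: methyltriphenylphosphonium bromide, C[P+](c1ccccc1)(c1ccccc1)c1ccccc1.[Br-]
Why: Wittig methylenation of the hindered C9 ketone, which has no α-hydrogen because C10 is quaternary, with excess ylide at elevated temperature; the C2 alkoxide formed in situ is inert and no stereocentre is touched.

Step 5
Reactants: 9 (R)-2-methylbutane-1,4-diol
Product: 10 (R)-4-(tert-butyldiphenylsilyloxy)-2-methylbutan-1-ol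
Conditions: TBDPSCl (1.0 equiv), imidazole, CH2Cl2, −20 °C
Reagents that add atoms: tert-butyl(chloro)diphenylsilane, CC(C)(C)[Si](Cl)(c1ccccc1)c1ccccc1
Why: Monosilylation in which the bulky silyl chloride should prefer the hydroxyl remote from the methyl branch, the regioisomer and the bis-ether being removed by chromatography; the stereocentre (future C13) comes from the chiral pool.

Step 6
Reactants: 10 (R)-4-(tert-butyldiphenylsilyloxy)-2-methylbutan-1-ol
Product: 11 (R)-(4-bromo-3-methylbutoxy)(tert-butyl)diphenylsilane
Conditions: CBr4, PPh3, CH2Cl2, 0 °C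
Reagents that add atoms: tetrabromomethane, BrC(Br)(Br)Br
Why: Appel bromination of the remaining primary alcohol under neutral conditions; the adjacent stereocentre is not involved.

Step 7
Reactants: 8 diene alcohol; 11 (R)-bromide
Product: 13 (13S)-15-(tert-butyldiphenylsilyloxy)labd-7-en-2α-ol, via bisborane 12 (not isolated)
Conditions: 9-BBN-H (2.5 equiv), THF, 0 → 40 °C; then 11 (1.5 equiv), NiCl2·MeOCH2CH2OMe (cat.), trans-N,N′-dimethylcyclohexane-1,2-diamine (cat.), KOtBu, i-BuOH, dioxane, 25 °C; aq. NH4Cl
Reagents that add atoms: 9-borabicyclo[3.3.1]nonane, B1C2CCCC1CCC2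
Why: 9-BBN should add anti-Markovnikov to the exocyclic 1,1-disubstituted alkene (boron to C11) and deliver hydrogen to C9 from the α face, anti to the axial C10 methyl, which sets C9 with the side chain β and equatorial while the trisubstituted C7=C8 bond is too hindered to react; the primary B-alkyl-9-BBN is then joined to bromide 11 by a nickel-catalysed alkyl–alkyl Suzuki–Miyaura coupling, whose radical-type activation of the bromide tolerates the β-branch and leaves C13 untouched, and the boron groups are lost in the coupling and the aqueous work-up.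

Step 8
Reactants: 13 silyl ether
Product: 14 (13S)-labd-7-ene-2α,15-diol
Conditions: Bu4NF, THF, 25 °C
Reagents that add atoms: none
Why: Fluoride-induced desilylation of the primary silyl ether; no other group reacts.

Step 9
Reactants: 14 (13S)-labd-7-ene-2α,15-diol; 15 (E)-caffeic acid
Product: 16 (13S)-2α-hydroxylabd-7-en-15-yl (E)-3-(3,4-dihydroxyphenyl)prop-2-enoate (target)
Conditions: PPh3, DIAD, THF, 0 → 25 °C
Reagents that add atoms: none
Why: Mitsunobu esterification in which only the carboxylic acid is acidic enough to act as pronucleophile and the unhindered primary C15 alcohol should be activated far faster than the secondary C2 alcohol, so the (E)-caffeate forms at C15 without protecting the catechol or C2–OH.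

Compound list
1 | (R)-(−)-carvone, (5R)-2-methyl-5-(prop-1-en-2-yl)cyclohex-2-en-1-one | CC1=CC[C@@H](C(C)=C)CC1=O | starting material
2 | lithium dienolate of 1 (O–Li on C1, C1=C6 and C2=C3) | CC1=CC[C@@H](C(C)=C)C=C1O[Li] | intermediate
3 | (5R,6S)-2,6-dimethyl-5-(prop-1-en-2-yl)cyclohex-2-en-1-one (trans-6-methylcarvone) | CC1=CC[C@@H](C(C)=C)[C@H](C)C1=O | intermediate
4 | lithium enolate of 3 (tetrasubstituted C1=C6 enolate) | CC1=CC[C@@H](C(C)=C)C(C)=C1O[Li] | intermediate
5 | (5S,6S)-6-allyl-2,6-dimethyl-5-(prop-1-en-2-yl)cyclohex-2-en-1-one (allyl trans, methyl cis to isopropenyl) | CC1=CC[C@@H](C(C)=C)[C@](C)(CC=C)C1=O | intermediate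
6 | (2S,5S,10S)-2α-formyloxy-4,4,8,10-tetramethyl-trans-decal-7-en-9-one | CC1=CC[C@H]2C(C)(C)C[C@H](OC=O)C[C@]2(C)C1=O | intermediate
7 | (2S,5S,10S)-2α-hydroxy-4,4,8,10-tetramethyl-trans-decal-7-en-9-one | CC1=CC[C@H]2C(C)(C)C[C@H](O)C[C@]2(C)C1=O | intermediate
8 | (2S,5S,10S)-4,4,8,10-tetramethyl-9-methylidene-trans-decal-7-en-2α-ol | CC1=CC[C@H]2C(C)(C)C[C@H](O)C[C@]2(C)C1=C | intermediate
9 | (R)-2-methylbutane-1,4-diol | OC[C@H](C)CCO | starting material
10 | (R)-4-(tert-butyldiphenylsilyloxy)-2-methylbutan-1-ol | OC[C@H](C)CCO[Si](c1ccccc1)(c1ccccc1)C(C)(C)C | intermediate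
11 | (R)-(4-bromo-3-methylbutoxy)(tert-butyl)diphenylsilane | BrC[C@H](C)CCO[Si](c1ccccc1)(c1ccccc1)C(C)(C)C | intermediate
12 | bisborane: 9α-H C11 B-alkyl-9-BBN carrying the C2 oxygen as its 9-BBN borinate (both boron groups come from 9-BBN-H and are lost before 13) | CC1=CC[C@H]2C(C)(C)C[C@H](OB3C4CCCC3CCC4)C[C@]2(C)[C@H]1CB1C2CCCC1CCC2 | intermediate
13 | (13S)-15-(tert-butyldiphenylsilyloxy)labd-7-en-2α-ol | CC1=CC[C@H]2C(C)(C)C[C@H](O)C[C@]2(C)[C@H]1CC[C@H](C)CCO[Si](c1ccccc1)(c1ccccc1)C(C)(C)C | intermediate
14 | (13S)-labd-7-ene-2α,15-diol | CC1=CC[C@H]2C(C)(C)C[C@H](O)C[C@]2(C)[C@H]1CC[C@H](C)CCO | intermediate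
15 | (E)-caffeic acid | OC(=O)/C=C/c1ccc(O)c(O)c1 | starting material
16 | (13S)-2α-hydroxylabd-7-en-15-yl (E)-caffeate, (2S,5S,9S,10S,13S) | CC1=CC[C@H]2C(C)(C)C[C@H](O)C[C@]2(C)[C@H]1CC[C@H](C)CCOC(=O)/C=C/c1ccc(O)c(O)c1 | target

Total step count: 9. Longest linear sequence: 7 (steps 1, 2, 3, 4, 7, 8, 9).

Steps most likely to fail

Step 3: proton loss or hydride shift at C5 may move the side-chain alkene into conjugation with the enone or scramble C5, and elimination at C2 may outrun formate capture. The fallback uses the stronger terminator of the chloro-olefin annulation, setting out from compound 3 and coming back at compound 7. Alkylation of the enolate of 3 with 2,3-dichloropropene gives (5S,6S)-6-(2-chloroallyl)-2,6-dimethyl-5-(prop-1-en-2-yl)cyclohex-2-en-1-one F1. HCO2H at 50 °C followed by aqueous H2SO4 closes ring A through the α-chloro cation and hydrolyses it to (5S,10S)-4,4,8,10-tetramethyl-trans-decal-7-ene-2,9-dione F2. NaBH4 in MeOH at −40 °C should reduce only the saturated C2 ketone, from the open α face, to the axial 2β-hydroxy enone F3. Mitsunobu inversion with 4-nitrobenzoic acid (PPh3, DIAD) gives the 2α-(4-nitrobenzoate) F4, and K2CO3/MeOH releases compound 7.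

Step 7: transmetalation of the hindered, β-branched alkylborane may be too slow, so that protodeboronation or β-hydride elimination takes over. The fallback reverses the polarity of the C11–C12 union, setting out from compound 8 and coming back at compound 13. Hydroboration with 9-BBN and oxidation (NaOH/H2O2) give 12,13,14,15,16-pentanorlabd-7-ene-2α,11-diol F5. I2/PPh3/imidazole converts its primary hydroxyl into 11-iodo-12,13,14,15,16-pentanorlabd-7-en-2α-ol F6. The Grignard reagent (R)-[4-(tert-butyldiphenylsilyloxy)-2-methylbutyl]magnesium bromide F7, made from bromide 11 and Mg in THF, is then coupled with F6 under Li2CuCl4 catalysis, one extra equivalent serving the C2–OH.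

Step 9: alkylation of the phenols or esterification of C2–OH with inversion may compete with acylation at C15. The fallback builds the cinnamate on the alcohol, setting out from compound 14 and ending at target 16. Meldrum's acid in toluene at 90 °C acylates the primary hydroxyl to the (13S)-2α-hydroxylabd-7-en-15-yl hydrogen malonate F8. Knoevenagel–Doebner condensation with 3,4-dihydroxybenzaldehyde (pyridine, cat. piperidine, 50 °C) then gives the (E)-caffeate with loss of CO2.

Further compounds
F1 | step 3 | (5S,6S)-6-(2-chloroallyl)-2,6-dimethyl-5-(prop-1-en-2-yl)cyclohex-2-en-1-one | CC1=CC[C@@H](C(C)=C)[C@](C)(CC(Cl)=C)C1=O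
F2 | step 3 | (5S,10S)-4,4,8,10-tetramethyl-trans-decal-7-ene-2,9-dione | CC1=CC[C@H]2C(C)(C)CC(=O)C[C@]2(C)C1=O
F3 | step 3 | (2R,5S,10S)-2β-hydroxy-4,4,8,10-tetramethyl-trans-decal-7-en-9-one | CC1=CC[C@H]2C(C)(C)C[C@@H](O)C[C@]2(C)C1=O
F4 | step 3 | (2S,5S,10S)-4,4,8,10-tetramethyl-9-oxo-trans-decal-7-en-2α-yl 4-nitrobenzoate | CC1=CC[C@H]2C(C)(C)C[C@H](OC(=O)c3ccc(cc3)[N+](=O)[O-])C[C@]2(C)C1=O
F5 | step 7 | 12,13,14,15,16-pentanorlabd-7-ene-2α,11-diol | CC1=CC[C@H]2C(C)(C)C[C@H](O)C[C@]2(C)[C@H]1CO
F6 | step 7 | 11-iodo-12,13,14,15,16-pentanorlabd-7-en-2α-ol | CC1=CC[C@H]2C(C)(C)C[C@H](O)C[C@]2(C)[C@H]1CI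
F7 | step 7 | (R)-[4-(tert-butyldiphenylsilyloxy)-2-methylbutyl]magnesium bromide | Br[Mg]C[C@H](C)CCO[Si](c1ccccc1)(c1ccccc1)C(C)(C)C
F8 | step 9 | (13S)-2α-hydroxylabd-7-en-15-yl hydrogen malonate | CC1=CC[C@H]2C(C)(C)C[C@H](O)C[C@]2(C)[C@H]1CC[C@H](C)CCOC(=O)CC(=O)O
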